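**Plan**

1. Numbering and enabling feature: C1 is the lactam carbonyl, the ansa chain runs to the benzylic carbinol C15, the arene is C16–C21 with N on C20 and O on C18 and C21. Because the lactam nitrogen is bonded to C20 of the benzene ring C16–C21, the 19-membered ring (N, C1–C15, C16, C21, C20) can be closed at N–C20 from a primary (2E,4Z)-dienamide and a C20 bromide.
2. Retrosynthetic cuts: the C7 carbamate, the two aryl O–Me bonds (through the quinone) and two O–Si bonds; N–C20 (ring); C3–C4 (alkyne–alkenyl iodide coupling); C4–C5 (one-carbon homologation); C6–C7 (aldol); C8=C9 (Wittig); C10–C11 (crotylation); C11–C12 (alkenyl addition, the alkenyl group later cut back to the C11 aldehyde); C14–C15 (crotylation); C15–C16 (formylation).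
3. Forward order: the chain grows linearly from the arene aldehyde (C15) towards C1; the macrolactam, the only ring formed, closes in step 21; carbamoylation, desilylation, oxidation to the quinone and reduction follow.
4. Stereochemistry: C14/C15 and C10/C11 come from (Z)-crotylboranes carrying isopinocampheyl groups (syn, reagent-controlled face); C12 from a ligand-controlled alkenylzinc addition; C6/C7 from an auxiliary-controlled titanium syn-aldol; 8E from a stabilised ylide, 2E from the iodoacrylamide, 4Z from cis-semireduction of the C4–C5 alkyne.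

Key step: step 21

Remark: in names Ar = 3-bromo-2,5-dimethoxyphenyl, TBS = tert-butyldimethylsilyl, TES = triethylsilyl, Ipc = isopinocampheyl; locants C1–C21 follow line 1.
Remark: 16, 18 and 24 are taken as purchasable (24 is otherwise two known steps from diethyl methylmalonate and iodoform, 18 one acylation from (R)-4-benzylthiazolidine-2-thione).
Remark: metal alkoxides that are only hydrolysed at work-up are not numbered; organometallic and acyl intermediates that are made first and then treated with a second reagent are.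

**Route**

Step 1
Reactants: 1 2,6-dibromo-4-methoxyphenol
Product: 2 1,3-dibromo-2,5-dimethoxybenzene
Conditions: MeI, K2CO3, acetone, reflux
Reagents that add atoms: iodomethane, CI
Why: Williamson O-methylation of the acidic phenol should go to completion, since the two ortho bromines do not block attack on the small electrophile.

Step 2
Reactants: 2 1,3-dibromo-2,5-dimethoxybenzene
Product: 4 3-bromo-2,5-dimethoxybenzaldehyde, via aryllithium 3 (not isolated)
Conditions: n-BuLi (1.0 equiv), Et2O, −78 °C; DMF, −78 °C to rt; aq. NH4Cl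
Reagents that add atoms: n-butyllithium, [Li]CCCC (lithium in 3 only); N,N-dimethylformamide, CN(C)C=O
Why: Bromine–lithium exchange at one of the two equivalent C–Br bonds is fast at −78 °C, the monolithio arene has no ortho leaving group and is formylated by DMF (Bouveault formylation), and the remaining bromide becomes the C20 handle.

Step 3
Reactants: 4 3-bromo-2,5-dimethoxybenzaldehyde
Product: 5 (1R,2S)-1-Ar-2-methylbut-3-en-1-ol
Conditions: cis-but-2-ene, KOt-Bu, n-BuLi, THF, −78 to −45 °C; (+)-Ipc2BOMe [from (−)-α-pinene], −78 °C; BF3·OEt2; 4, −78 °C; NaOH, H2O2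
Reagents that add atoms: (Z)-but-2-enyldiisopinocampheylborane (made in the flask from cis-but-2-ene), C/C=C\CB([C@H]1C[C@H]2C[C@@H]([C@@H]1C)C2(C)C)[C@H]1C[C@H]2C[C@@H]([C@@H]1C)C2(C)C
Why: Brown (Z)-crotylboration through a closed chair transition state turns the (Z)-geometry into the C14/C15 syn relationship, and the isopinocampheyl groups from (−)-α-pinene send the crotyl group to the Re face of the aldehyde, which sets C15 as R and C14 as S.

Step 4
Reactants: 5 (1R,2S)-1-Ar-2-methylbut-3-en-1-ol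
Product: 6 (1R,2S)-1-Ar-2-methyl-1-(TBS-oxy)but-3-ene
Conditions: TBSOTf, 2,6-lutidine, CH2Cl2, 0 °C
Reagents that add atoms: tert-butyldimethylsilyl trifluoromethanesulfonate, CC(C)(C)[Si](C)(C)OS(=O)(=O)C(F)(F)F
Why: Silylation with the silyl triflate overcomes the hindrance of the benzylic secondary alcohol and masks C15–OH until the carbamate is in place.

Step 5
Reactants: 6 (1R,2S)-1-Ar-2-methyl-1-(TBS-oxy)but-3-ene
Product: 8 (3S,4R)-4-Ar-3-methyl-4-(TBS-oxy)butan-1-ol, via alkylborane 7 (not isolated)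
Conditions: 9-BBN, THF, 0 °C to rt; NaOH, H2O2
Reagents that add atoms: 9-borabicyclo[3.3.1]nonane, C1CCC2CCCC1B2 (boron in 7 only); hydrogen peroxide, OO
Why: Anti-Markovnikov hydroboration–oxidation with the bulky borane places oxygen on the terminal carbon C12 and leaves C13 as the methylene of the target.

Step 6
Reactants: 8 (3S,4R)-4-Ar-3-methyl-4-(TBS-oxy)butan-1-ol
Product: 9 (3S,4R)-4-Ar-3-methyl-4-(TBS-oxy)butanal
Conditions: Dess–Martin periodinane, NaHCO3, CH2Cl2, rt
Reagents that add atoms: none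
Why: Dess–Martin oxidation converts the primary alcohol into the C12 aldehyde under buffered conditions that do not touch the silyl ether or the aryl bromide.

Step 7
Reactants: 9 (3S,4R)-4-Ar-3-methyl-4-(TBS-oxy)butanal
Product: 10 (1R,2S,4S,5E)-1-Ar-2-methyl-1-(TBS-oxy)dec-5-en-4-ol
Conditions: hex-1-yne, Cy2BH, toluene, 0 °C to rt; Me2Zn, −78 °C; (2R)-3-exo-morpholinoisoborneol [(+)-MIB, 5 mol %]; 9, −30 to 0 °C; aq. NH4Cl
Reagents that add atoms: (E)-hex-1-enyl(methyl)zinc (made in the flask from hex-1-yne, CCCCC#C), CCCC/C=C/[Zn]C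
Why: Amino-alcohol-catalysed enantioselective addition of an alkenylzinc reagent (alkyne hydroboration, boron-to-zinc exchange, ligand-accelerated addition) should deliver the alkenyl group to the Re face under control of (+)-MIB, the antipode of the ligand that makes (S)-1-phenylpropan-1-ol from benzaldehyde and Et2Zn, and so set C12 as S with little influence from the remote C14 and C15 centres.

Step 8
Reactants: 10 (1R,2S,4S,5E)-1-Ar-2-methyl-1-(TBS-oxy)dec-5-en-4-ol
Product: 11 (1R,2S,4S,5E)-1-Ar-4-methoxy-2-methyl-1-(TBS-oxy)dec-5-ene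
Conditions: NaH, MeI, THF/DMF, 0 °C to rt
Reagents that add atoms: iodomethane, CI
Why: Williamson methylation of the allylic alkoxide installs the C12 methyl ether and leaves the silyl ether and the aryl bromide alone.

Step 9
Reactants: 11 (1R,2S,4S,5E)-1-Ar-4-methoxy-2-methyl-1-(TBS-oxy)dec-5-ene
Product: 12 (2S,4S,5R)-5-Ar-2-methoxy-4-methyl-5-(TBS-oxy)pentanal
Conditions: OsO4 (2 mol %), NaIO4, 2,6-lutidine, dioxane/H2O, rt
Reagents that add atoms: sodium periodate, [Na+].[O-]I(=O)(=O)=O (oxygen delivered through OsO4)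
Why: Lemieux–Johnson cleavage (osmium-catalysed dihydroxylation, then periodate glycol fission) cuts the alkenyl group back to the C11 aldehyde without attacking the electron-rich arene, and the α-methoxy aldehyde is used at once so that C12 does not epimerise.

Step 10
Reactants: 12 (2S,4S,5R)-5-Ar-2-methoxy-4-methyl-5-(TBS-oxy)pentanal
Product: 13 (3S,4R,5S,7S,8R)-8-Ar-5-methoxy-3,7-dimethyl-8-(TBS-oxy)oct-1-en-4-ol
Conditions: cis-but-2-ene, KOt-Bu, n-BuLi, THF, −78 to −45 °C; (+)-Ipc2BOMe, −78 °C; BF3·OEt2; 12, −78 °C; NaOH, H2O2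
Reagents that add atoms: (Z)-but-2-enyldiisopinocampheylborane (made in the flask from cis-but-2-ene), C/C=C\CB([C@H]1C[C@H]2C[C@@H]([C@@H]1C)C2(C)C)[C@H]1C[C@H]2C[C@@H]([C@@H]1C)C2(C)C
Why: Brown (Z)-crotylboration gives the C10/C11 syn adduct, and the Re-face preference of the reagent coincides with the Felkin–Cornforth preference of the α-methoxy aldehyde (matched pair), so that C11 becomes R, anti to the C12 methoxy group, and C10 becomes S.

Step 11
Reactants: 13 (3S,4R,5S,7S,8R)-8-Ar-5-methoxy-3,7-dimethyl-8-(TBS-oxy)oct-1-en-4-ol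
Product: 14 (3S,4R,5S,7S,8R)-8-Ar-4,5-dimethoxy-3,7-dimethyl-8-(TBS-oxy)oct-1-ene
Conditions: NaH, MeI, THF/DMF, 0 °C to rt
Reagents that add atoms: iodomethane, CI
Why: Williamson methylation of the C11 alkoxide completes the anti-C11,C12-dimethoxy unit.

Step 12
Reactants: 14 (3S,4R,5S,7S,8R)-8-Ar-4,5-dimethoxy-3,7-dimethyl-8-(TBS-oxy)oct-1-ene
Product: 15 (2R,3R,4S,6S,7R)-7-Ar-3,4-dimethoxy-2,6-dimethyl-7-(TBS-oxy)heptanal
Conditions: OsO4 (2 mol %), NaIO4, 2,6-lutidine, dioxane/H2O, rt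
Reagents that add atoms: sodium periodate, [Na+].[O-]I(=O)(=O)=O (oxygen delivered through OsO4)
Why: Lemieux–Johnson cleavage of the terminal vinyl group unmasks the C9 aldehyde under buffered conditions that should not epimerise C10.

Step 13
Reactants: 15 (2R,3R,4S,6S,7R)-7-Ar-3,4-dimethoxy-2,6-dimethyl-7-(TBS-oxy)heptanal; 16 2-(triphenylphosphoranylidene)propanal
Product: 17 (2E,4S,5R,6S,8S,9R)-9-Ar-5,6-dimethoxy-2,4,8-trimethyl-9-(TBS-oxy)non-2-enal
Conditions: toluene, 90 °C
Reagents that add atoms: none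
Why: Wittig olefination with the stabilised formyl ylide gives the trisubstituted enal with 8E geometry under neutral conditions that leave C10 intact, and the α-branched enal formed reacts too slowly with the ylide to be homologated again.

Step 14
Reactants: 17 (2E,4S,5R,6S,8S,9R)-9-Ar-5,6-dimethoxy-2,4,8-trimethyl-9-(TBS-oxy)non-2-enal; 18 (R)-4-benzyl-3-propanoyl-1,3-thiazolidine-2-thione
Product: 20 (2R,3R,4E,6S,7R,8S,10S,11R)-11-Ar-1-[(4R)-4-benzyl-2-thioxo-1,3-thiazolidin-3-yl]-3-hydroxy-7,8-dimethoxy-2,4,6,10-tetramethyl-11-(TBS-oxy)undec-4-en-1-one, via titanium enolate 19 (not isolated)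
Conditions: 18, TiCl4, i-Pr2NEt, N-methylpyrrolidin-2-one, CH2Cl2, 0 °C; 17, −78 to 0 °C
Reagents that add atoms: titanium tetrachloride, Cl[Ti](Cl)(Cl)Cl (titanium and chlorine in 19 only)
Why: In this Crimmins titanium aldol the chlorotitanium (Z)-enolate reacts through a non-chelated Zimmerman–Traxler chair in which the (4R)-benzyl group shields one enolate face, which should give the C6/C7 syn adduct in the configuration of the target (2R,3R in 20).

Step 15
Reactants: 20 syn-aldol adduct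
Product: 21 3-O-TES ether of 20
Conditions: TESOTf, 2,6-lutidine, CH2Cl2, −78 °C
Reagents that add atoms: triethylsilyl trifluoromethanesulfonate, CC[Si](CC)(CC)OS(=O)(=O)C(F)(F)F
Why: Silylation gives a C7 triethylsilyl ether that blocks retro-aldol cleavage and can later be removed in the presence of the C15 TBS ether.

Step 16
Reactants: 21 3-O-TES ether of 20
Product: 22 (2R,3R,4E,6S,7R,8S,10S,11R)-11-Ar-7,8-dimethoxy-2,4,6,10-tetramethyl-11-(TBS-oxy)-3-(TES-oxy)undec-4-enal
Conditions: i-Bu2AlH, CH2Cl2, −78 °C; aq. potassium sodium tartrate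
Reagents that add atoms: none
Why: Hydride reduction of the activated N-acylthiazolidinethione stops at the aldehyde because the tetrahedral aluminium adduct is stable at −78 °C, and it releases the auxiliary without epimerising C6.

Step 17
Reactants: 22 (2R,3R,4E,6S,7R,8S,10S,11R)-11-Ar-7,8-dimethoxy-2,4,6,10-tetramethyl-11-(TBS-oxy)-3-(TES-oxy)undec-4-enal
Product: 23 (3S,4R,5E,7S,8R,9S,11S,12R)-12-Ar-8,9-dimethoxy-3,5,7,11-tetramethyl-12-(TBS-oxy)-4-(TES-oxy)dodec-5-en-1-yne
Conditions: dimethyl (1-diazo-2-oxopropyl)phosphonate, K2CO3, MeOH, 0 °C to rt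
Reagents that add atoms: dimethyl (1-diazo-2-oxopropyl)phosphonate, CC(=O)C(=[N+]=[N-])P(=O)(OC)OC
Why: The Ohira–Bestmann variant of the Seyferth–Gilbert homologation adds C4 and turns the aldehyde into the terminal alkyne with carbonate as the only base, which should be mild enough to keep C6 and the β-silyloxy group intact.

Step 18
Reactants: 24 (E)-3-iodo-2-methylprop-2-enoic acid
Product: 26 (E)-3-iodo-2-methylprop-2-enamide, via acid chloride 25 (not isolated)
Conditions: (COCl)2, DMF (cat.), CH2Cl2, 0 °C to rt; aq. NH3, THF, 0 °C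
Reagents that add atoms: oxalyl chloride, O=C(Cl)C(=O)Cl (chlorine in 25 only); ammonia, N
Why: Acid chloride formation followed by ammonolysis gives the primary amide and leaves the (E)-alkenyl iodide unchanged.

Step 19
Reactants: 23 alkyne; 26 (E)-3-iodo-2-methylprop-2-enamide
Product: 27 (2E,6S,7R,8E,10S,11R,12S,14S,15R)-15-Ar-11,12-dimethoxy-2,6,8,10,14-pentamethyl-15-(TBS-oxy)-7-(TES-oxy)pentadeca-2,8-dien-4-ynamide
Conditions: Pd(PPh3)2Cl2 (5 mol %), CuI (10 mol %), Et3N, THF, rt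
Reagents that add atoms: none
Why: Sonogashira coupling joins C3 to C4 with retention of the 2E geometry, and at room temperature zerovalent palladium inserts into the alkenyl iodide but not into the electron-rich, ortho-substituted aryl bromide.

Step 20
Reactants: 27 enynamide
Product: 28 (2E,4Z,6S,7R,8E,10S,11R,12S,14S,15R)-15-Ar-11,12-dimethoxy-2,6,8,10,14-pentamethyl-15-(TBS-oxy)-7-(TES-oxy)pentadeca-2,4,8-trienamide
Conditions: Zn dust activated with Cu(OAc)2 and AgNO3, MeOH/H2O, 40 °C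
Reagents that add atoms: none
Why: Zinc–copper–silver semireduction of the conjugated enyne (Boland reduction) adds two hydrogens cis to give the 4Z alkene, and should not over-reduce, remove the bromide or isomerise the 2E alkene.

Step 21
Reactants: 28 seco (2E,4Z)-dienamide
Product: 29 protected macrolactam (N–C20 bond formed; 7-O-TES, 15-O-TBS, 11,12,18,21-tetramethoxy)
Conditions: CuI (0.5 equiv), N,N'-dimethylethylenediamine (1 equiv), K2CO3 (3 equiv), toluene (2 mM, slow addition of 28), 100 °C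
Reagents that add atoms: none
Why: K2CO3 deprotonates the primary amide on monovalent copper to give a diamine-ligated copper amidate, which adds oxidatively to the C20–Br bond and then forms the N–C20 bond by reductive elimination from trivalent copper. The closest known reaction type is the Goldberg amidation of aryl halides with CuI and a 1,2-diamine, used here intramolecularly as it has been to close ansamycin-type macrolactams. The 19-membered ring (N, C1–C15, C16, C21, C20) closes by macrocyclisation through C–N cross-coupling at the aryl carbon, helped by high dilution and by the rigid diene, alkene and arene segments of the chain. No stereocentre is formed, and none of the seven existing ones is adjacent to a carbonyl group, so the carbonate base cannot epimerise them. N-arylation is secured over O-arylation because the amidate binds copper through nitrogen and both alcohols are silylated (C7 OTES, C15 OTBS), and the bromide, flanked only by C21–OMe and C19–H, has a substitution pattern that this coupling accepts. The 4Z alkene should survive because the ring closes at nitrogen and C1 is never activated as an acyl electrophile, the usual cause of 4Z to 4E isomerisation.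

Step 22
Reactants: 29 protected macrolactam
Product: 30 C7 alcohol (29 without the TES group)
Conditions: HF·pyridine, pyridine, THF, 0 °C
Reagents that add atoms: none
Why: Buffered fluoride cleaves the triethylsilyl ether much faster than the hindered benzylic TBS ether, so that only C7–OH should be freed.

Step 23
Reactants: 30 C7 alcohol
Product: 32 C7 carbamate (15-O-TBS), via trichloroacetylcarbamate 31 (not isolated)
Conditions: Cl3CC(O)NCO, CH2Cl2, 0 °C; K2CO3, MeOH, rt
Reagents that add atoms: trichloroacetyl isocyanate, O=C=NC(=O)C(Cl)(Cl)Cl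
Why: Acylation of the only free hydroxyl by the electrophilic isocyanate and methanolysis of the trichloroacetyl group (Kočovský carbamoylation) gives the primary C7 carbamate, the anilide nitrogen being too hindered and too weakly nucleophilic to compete.

Step 24
Reactants: 32 C7 carbamate (15-O-TBS)
Product: 33 C7 carbamate with free C15–OH (18,21-di-O-methyl)
Conditions: HF·pyridine, THF, 0 °C to rt
Reagents that add atoms: none
Why: Unbuffered fluoride removes the C15 silyl ether, and the primary carbamate and the lactam are stable to these conditions.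

Step 25
Reactants: 33 dimethoxyarene carbamate
Product: 34 quinone (carbonyls at C18 and C21)
Conditions: (NH4)2Ce(NO3)6, MeCN/H2O, 0 °C
Reagents that add atoms: water, O
Why: Oxidative demethylation of the para-dimethoxyarene by tetravalent cerium proceeds through the arene radical cation, to which water adds at C18 and C21 with loss of methanol, and should give the amido-benzoquinone faster than any oxidation of the benzylic alcohol or the alkenes.

Step 26
Reactants: 34 quinone
Product: 35 CNP0532580.1 (hydroquinone target)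
Conditions: Na2S2O4, EtOAc/H2O, rt, under argon
Reagents that add atoms: none
Why: Dithionite reduces the quinone to the hydroquinone by two-electron, two-proton transfer, and work-up under argon keeps the air-sensitive product from reoxidising.

**Compound list**

1 | 2,6-dibromo-4-methoxyphenol | COc1cc(Br)c(O)c(Br)c1 | starting material
2 | 1,3-dibromo-2,5-dimethoxybenzene | COc1cc(Br)c(OC)c(Br)c1 | intermediate
3 | (3-bromo-2,5-dimethoxyphenyl)lithium, formed in the flask | [Li]c1cc(OC)cc(Br)c1OC | intermediate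
4 | 3-bromo-2,5-dimethoxybenzaldehyde | O=Cc1cc(OC)cc(Br)c1OC | intermediate
5 | (1R,2S)-1-Ar-2-methylbut-3-en-1-ol | C=C[C@H](C)[C@@H](O)c1cc(OC)cc(Br)c1OC | intermediate
6 | (1R,2S)-1-Ar-2-methyl-1-(TBS-oxy)but-3-ene | C=C[C@H](C)[C@@H](O[Si](C)(C)C(C)(C)C)c1cc(OC)cc(Br)c1OC | intermediate
7 | 9-[(3S,4R)-4-Ar-3-methyl-4-(TBS-oxy)butyl]-9-borabicyclo[3.3.1]nonane, formed in the flask | C1CCC2CCCC1B2CC[C@H](C)[C@@H](O[Si](C)(C)C(C)(C)C)c1cc(OC)cc(Br)c1OC | intermediate
8 | (3S,4R)-4-Ar-3-methyl-4-(TBS-oxy)butan-1-ol | OCC[C@H](C)[C@@H](O[Si](C)(C)C(C)(C)C)c1cc(OC)cc(Br)c1OC | intermediate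
9 | (3S,4R)-4-Ar-3-methyl-4-(TBS-oxy)butanal | O=CC[C@H](C)[C@@H](O[Si](C)(C)C(C)(C)C)c1cc(OC)cc(Br)c1OC | intermediate
10 | (1R,2S,4S,5E)-1-Ar-2-methyl-1-(TBS-oxy)dec-5-en-4-ol | CCCC/C=C/[C@@H](O)C[C@H](C)[C@@H](O[Si](C)(C)C(C)(C)C)c1cc(OC)cc(Br)c1OC | intermediate
11 | (1R,2S,4S,5E)-1-Ar-4-methoxy-2-methyl-1-(TBS-oxy)dec-5-ene | CCCC/C=C/[C@@H](OC)C[C@H](C)[C@@H](O[Si](C)(C)C(C)(C)C)c1cc(OC)cc(Br)c1OC | intermediate
12 | (2S,4S,5R)-5-Ar-2-methoxy-4-methyl-5-(TBS-oxy)pentanal | O=C[C@@H](OC)C[C@H](C)[C@@H](O[Si](C)(C)C(C)(C)C)c1cc(OC)cc(Br)c1OC | intermediate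
13 | (3S,4R,5S,7S,8R)-8-Ar-5-methoxy-3,7-dimethyl-8-(TBS-oxy)oct-1-en-4-ol | C=C[C@H](C)[C@@H](O)[C@@H](OC)C[C@H](C)[C@@H](O[Si](C)(C)C(C)(C)C)c1cc(OC)cc(Br)c1OC | intermediate
14 | (3S,4R,5S,7S,8R)-8-Ar-4,5-dimethoxy-3,7-dimethyl-8-(TBS-oxy)oct-1-ene | C=C[C@H](C)[C@@H](OC)[C@@H](OC)C[C@H](C)[C@@H](O[Si](C)(C)C(C)(C)C)c1cc(OC)cc(Br)c1OC | intermediate
15 | (2R,3R,4S,6S,7R)-7-Ar-3,4-dimethoxy-2,6-dimethyl-7-(TBS-oxy)heptanal | O=C[C@H](C)[C@@H](OC)[C@@H](OC)C[C@H](C)[C@@H](O[Si](C)(C)C(C)(C)C)c1cc(OC)cc(Br)c1OC | intermediate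
16 | 2-(triphenylphosphoranylidene)propanal | CC(C=O)=P(c1ccccc1)(c1ccccc1)c1ccccc1 | starting material
17 | (2E,4S,5R,6S,8S,9R)-9-Ar-5,6-dimethoxy-2,4,8-trimethyl-9-(TBS-oxy)non-2-enal | O=C/C(C)=C/[C@H](C)[C@@H](OC)[C@@H](OC)C[C@H](C)[C@@H](O[Si](C)(C)C(C)(C)C)c1cc(OC)cc(Br)c1OC | intermediate
18 | (R)-4-benzyl-3-propanoyl-1,3-thiazolidine-2-thione | CCC(=O)N1C(=S)SC[C@H]1Cc1ccccc1 | starting material
19 | trichlorotitanium (Z)-enolate of 18, formed in the flask | C/C=C(\O[Ti](Cl)(Cl)Cl)N1C(=S)SC[C@H]1Cc1ccccc1 | intermediate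
20 | (2R,3R,4E,6S,7R,8S,10S,11R)-11-Ar-1-[(4R)-4-benzyl-2-thioxo-1,3-thiazolidin-3-yl]-3-hydroxy-7,8-dimethoxy-2,4,6,10-tetramethyl-11-(TBS-oxy)undec-4-en-1-one | S=C1SC[C@@H](Cc2ccccc2)N1C(=O)[C@H](C)[C@@H](O)/C(C)=C/[C@H](C)[C@@H](OC)[C@@H](OC)C[C@H](C)[C@@H](O[Si](C)(C)C(C)(C)C)c1cc(OC)cc(Br)c1OC | intermediate
21 | 3-O-TES ether of 20 | S=C1SC[C@@H](Cc2ccccc2)N1C(=O)[C@H](C)[C@@H](O[Si](CC)(CC)CC)/C(C)=C/[C@H](C)[C@@H](OC)[C@@H](OC)C[C@H](C)[C@@H](O[Si](C)(C)C(C)(C)C)c1cc(OC)cc(Br)c1OC | intermediate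
22 | (2R,3R,4E,6S,7R,8S,10S,11R)-11-Ar-7,8-dimethoxy-2,4,6,10-tetramethyl-11-(TBS-oxy)-3-(TES-oxy)undec-4-enal | O=C[C@H](C)[C@@H](O[Si](CC)(CC)CC)/C(C)=C/[C@H](C)[C@@H](OC)[C@@H](OC)C[C@H](C)[C@@H](O[Si](C)(C)C(C)(C)C)c1cc(OC)cc(Br)c1OC | intermediate
23 | (3S,4R,5E,7S,8R,9S,11S,12R)-12-Ar-8,9-dimethoxy-3,5,7,11-tetramethyl-12-(TBS-oxy)-4-(TES-oxy)dodec-5-en-1-yne | C#C[C@H](C)[C@@H](O[Si](CC)(CC)CC)/C(C)=C/[C@H](C)[C@@H](OC)[C@@H](OC)C[C@H](C)[C@@H](O[Si](C)(C)C(C)(C)C)c1cc(OC)cc(Br)c1OC | intermediate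
24 | (E)-3-iodo-2-methylprop-2-enoic acid | OC(=O)/C(C)=C/I | starting material
25 | (E)-3-iodo-2-methylprop-2-enoyl chloride, formed in the flask | ClC(=O)/C(C)=C/I | intermediate
26 | (E)-3-iodo-2-methylprop-2-enamide | NC(=O)/C(C)=C/I | intermediate
27 | (2E,6S,7R,8E,10S,11R,12S,14S,15R)-15-Ar-11,12-dimethoxy-2,6,8,10,14-pentamethyl-15-(TBS-oxy)-7-(TES-oxy)pentadeca-2,8-dien-4-ynamide | NC(=O)/C(C)=C/C#C[C@H](C)[C@@H](O[Si](CC)(CC)CC)/C(C)=C/[C@H](C)[C@@H](OC)[C@@H](OC)C[C@H](C)[C@@H](O[Si](C)(C)C(C)(C)C)c1cc(OC)cc(Br)c1OC | intermediate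
28 | (2E,4Z,6S,7R,8E,10S,11R,12S,14S,15R)-15-Ar-11,12-dimethoxy-2,6,8,10,14-pentamethyl-15-(TBS-oxy)-7-(TES-oxy)pentadeca-2,4,8-trienamide | NC(=O)/C(C)=C/C=C\[C@H](C)[C@@H](O[Si](CC)(CC)CC)/C(C)=C/[C@H](C)[C@@H](OC)[C@@H](OC)C[C@H](C)[C@@H](O[Si](C)(C)C(C)(C)C)c1cc(OC)cc(Br)c1OC | intermediate
29 | protected macrolactam: 19-membered lactam with N on C20, 2E,4Z,8E, 6S,7R,10S,11R,12S,14S,15R; 11,12,18,21-tetramethoxy, 7-O-TES, 15-O-TBS | CO[C@H]1[C@@H](OC)C[C@H](C)[C@@H](O[Si](C)(C)C(C)(C)C)c2cc(OC)cc(c2OC)NC(=O)/C(C)=C/C=C\[C@H](C)[C@@H](O[Si](CC)(CC)CC)/C(C)=C/[C@@H]1C | intermediate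
30 | C7 alcohol: 29 with free C7–OH, 15-O-TBS | CO[C@H]1[C@@H](OC)C[C@H](C)[C@@H](O[Si](C)(C)C(C)(C)C)c2cc(OC)cc(c2OC)NC(=O)/C(C)=C/C=C\[C@H](C)[C@@H](O)/C(C)=C/[C@@H]1C | intermediate
31 | C7 N-(trichloroacetyl)carbamate of 30, formed in the flask | CO[C@H]1[C@@H](OC)C[C@H](C)[C@@H](O[Si](C)(C)C(C)(C)C)c2cc(OC)cc(c2OC)NC(=O)/C(C)=C/C=C\[C@H](C)[C@@H](OC(=O)NC(=O)C(Cl)(Cl)Cl)/C(C)=C/[C@@H]1C | intermediate
32 | C7 carbamate, 15-O-TBS, 18,21-di-O-methyl | CO[C@H]1[C@@H](OC)C[C@H](C)[C@@H](O[Si](C)(C)C(C)(C)C)c2cc(OC)cc(c2OC)NC(=O)/C(C)=C/C=C\[C@H](C)[C@@H](OC(N)=O)/C(C)=C/[C@@H]1C | intermediate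
33 | C7 carbamate with free C15–OH, 18,21-di-O-methyl | CO[C@H]1[C@@H](OC)C[C@H](C)[C@@H](O)c2cc(OC)cc(c2OC)NC(=O)/C(C)=C/C=C\[C@H](C)[C@@H](OC(N)=O)/C(C)=C/[C@@H]1C | intermediate
34 | quinone of the target (C18 and C21 carbonyls) | CO[C@H]1[C@@H](OC)C[C@H](C)[C@@H](O)C2=CC(=O)C=C(NC(=O)/C(C)=C/C=C\[C@H](C)[C@@H](OC(N)=O)/C(C)=C/[C@@H]1C)C2=O | intermediate
35 | CNP0532580.1: (2E,4Z,6S,7R,8E,10S,11R,12S,14S,15R) hydroquinone macrolactam with C7 carbamate, C11 and C12 methoxy, C15, C18 and C21 hydroxy | CO[C@H]1[C@@H](OC)C[C@H](C)[C@@H](O)c2cc(O)cc(c2O)NC(=O)/C(C)=C/C=C\[C@H](C)[C@@H](OC(N)=O)/C(C)=C/[C@@H]1C | target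

**Count and risks**

Total step count: 26. Longest linear sequence: 25 (steps 1–17 and 19–26; step 18 is a one-step side branch).

Steps most likely to fail:

- Step 7. Facial selectivity of the ligand-controlled alkenylzinc addition may be poor, because the remote C14 and C15 centres give no help and the Lewis-basic ethers may slow the chiral catalyst relative to the background reaction. Fallback: set out from 10 as the C12 epimer mixture that the step then delivers. Oxidise it with Dess–Martin periodinane to the single enone (1R,2S,5E)-1-Ar-2-methyl-1-(TBS-oxy)dec-5-en-4-one F1. Reduce F1 with (R)-2-methyl-CBS-oxazaborolidine and catecholborane in toluene at −78 °C; reagent control on the (E)-enone should give the 12S alcohol. The route is rejoined at 10.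

- Step 17. Under the basic Ohira–Bestmann conditions C6 may epimerise, the C7 silyloxy group may be lost by β-elimination into conjugation with the C8–C9 alkene, or the TES ether may be cleaved by methanol. Fallback: set out from 22. Stork–Zhao olefination [(iodomethyl)triphenylphosphonium iodide, NaN(SiMe3)2, THF/DMPU, −78 °C] gives the (Z)-alkenyl iodide (1Z,3S,4R,5E,7S,8R,9S,11S,12R)-12-Ar-1-iodo-8,9-dimethoxy-3,5,7,11-tetramethyl-12-(TBS-oxy)-4-(TES-oxy)dodeca-1,5-diene F2. Stille coupling of F2 [Pd2(dba)3, AsPh3, N-methylpyrrolidin-2-one, rt] with (E)-2-methyl-3-(trimethylstannyl)prop-2-enamide F3, made from 26 with Me3SnSnMe3 and Pd(PPh3)4, gives the dienamide with retention at both alkenes. The route is rejoined at 28, by-passing 23 and 27.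

- Step 21. Oligomerisation may outrun ring closure, or the copper amidate may stall before insertion into the hindered C20–Br bond. Fallback (ring closure by acylation at C1–N): set out from 23. Sonogashira coupling with acid 24 gives the enyne acid (2E,6S,7R,8E,10S,11R,12S,14S,15R)-15-Ar-11,12-dimethoxy-2,6,8,10,14-pentamethyl-15-(TBS-oxy)-7-(TES-oxy)pentadeca-2,8-dien-4-ynoic acid F4. Zinc–copper–silver semireduction gives the (2E,4Z)-trienoic acid F5. Amination of the aryl bromide (CuI, L-proline, aq. NH3, K2CO3, DMSO, 70 °C) gives the corresponding 15-(3-amino-2,5-dimethoxyphenyl) trienoic acid F6. Macrolactamisation of F6 with bis(2-oxo-3-oxazolidinyl)phosphinic chloride and i-Pr2NEt in toluene at high dilution rejoins the route at 29.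

Further compounds
F1 | step 7 | (1R,2S,5E)-1-Ar-2-methyl-1-(TBS-oxy)dec-5-en-4-one | CCCC/C=C/C(=O)C[C@H](C)[C@@H](O[Si](C)(C)C(C)(C)C)c1cc(OC)cc(Br)c1OC
F2 | step 17 | (1Z,3S,4R,5E,7S,8R,9S,11S,12R)-12-Ar-1-iodo-8,9-dimethoxy-3,5,7,11-tetramethyl-12-(TBS-oxy)-4-(TES-oxy)dodeca-1,5-diene | I/C=C\[C@H](C)[C@@H](O[Si](CC)(CC)CC)/C(C)=C/[C@H](C)[C@@H](OC)[C@@H](OC)C[C@H](C)[C@@H](O[Si](C)(C)C(C)(C)C)c1cc(OC)cc(Br)c1OC
F3 | step 17 | (E)-2-methyl-3-(trimethylstannyl)prop-2-enamide | NC(=O)/C(C)=C/[Sn](C)(C)C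
F4 | step 21 | (2E,6S,7R,8E,10S,11R,12S,14S,15R)-15-Ar-11,12-dimethoxy-2,6,8,10,14-pentamethyl-15-(TBS-oxy)-7-(TES-oxy)pentadeca-2,8-dien-4-ynoic acid | OC(=O)/C(C)=C/C#C[C@H](C)[C@@H](O[Si](CC)(CC)CC)/C(C)=C/[C@H](C)[C@@H](OC)[C@@H](OC)C[C@H](C)[C@@H](O[Si](C)(C)C(C)(C)C)c1cc(OC)cc(Br)c1OC
F5 | step 21 | (2E,4Z,6S,7R,8E,10S,11R,12S,14S,15R)-15-Ar-11,12-dimethoxy-2,6,8,10,14-pentamethyl-15-(TBS-oxy)-7-(TES-oxy)pentadeca-2,4,8-trienoic acid | OC(=O)/C(C)=C/C=C\[C@H](C)[C@@H](O[Si](CC)(CC)CC)/C(C)=C/[C@H](C)[C@@H](OC)[C@@H](OC)C[C@H](C)[C@@H](O[Si](C)(C)C(C)(C)C)c1cc(OC)cc(Br)c1OC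
F6 | step 21 | (2E,4Z,6S,7R,8E,10S,11R,12S,14S,15R)-15-(3-amino-2,5-dimethoxyphenyl)-11,12-dimethoxy-2,6,8,10,14-pentamethyl-15-(TBS-oxy)-7-(TES-oxy)pentadeca-2,4,8-trienoic acid | OC(=O)/C(C)=C/C=C\[C@H](C)[C@@H](O[Si](CC)(CC)CC)/C(C)=C/[C@H](C)[C@@H](OC)[C@@H](OC)C[C@H](C)[C@@H](O[Si](C)(C)C(C)(C)C)c1cc(OC)cc(N)c1OC
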